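A direct plan would protect the catechol aldehyde as its bis(isopropyl) ether A1, build a 3-arylpropanoyl oxazolidinone from it, alkylate that with a bromoacetate and close the β-benzyl-γ-butyrolactone A2.
A second A1 would then be added to the lactone enolate (aldol adduct A3), the benzylic hydroxyl removed, the lactone reduced to a diol, and the dimesylate A4 reduced to the dimethyl compound A5 before Lewis-acid deprotection.
Weakest would be the lactone detour: auxiliary acylation, alkylation, reductive cleavage, lactonisation, lactone reduction, mesylation and hydride displacement would serve only to turn two carboxyl-level carbons into the two CH3 groups, and the monomesylate on the way to A4 could close to a tetrahydrofuran.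
Next would be the aldol step to A3: it would create a carbinol centre without control that must then be erased, would rest on substrate control alone for the trans relation, and would bring in the second aryl half separately although the target is C2-symmetric.
Last would be the final cleavage of four isopropyl ethers beside two methyl ethers with BCl3: selectivity between two kinds of aryl ether would be asked of the most valuable material, where loss of OCH3 cannot be repaired.

**Plan of the new route**

The target has a C2 axis through the midpoint of the C2–C3 bond of the butane chain, so C2/C3, the two methyl groups, C1/C4 and the two trioxygenated benzene rings are pairwise equivalent.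
The retrosynthesis first cuts the C–H bonds at C2 and C3 (and at C1 and C4), back to the flat, achiral (1E,3E)-1,4-diaryl-2,3-dimethylbuta-1,3-diene.
The C2–C3 bond of that diene is then cut by a homocoupling into two identical alkenylboronates, each from an arylpropyne (aryl–C(sp) bond) and one bromoarene.
No ring is formed: both benzene rings are bought in 5-bromo-2-hydroxy-3-methoxybenzaldehyde.
There is no lactone and no carboxyl carbon to reduce (the methyl groups enter as propyne), no centre made to be erased (one catalyst sets both in two identical events), and the catechols are benzyl ethers that leave by neutral hydrogenolysis.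

Key step: step 6

Abbreviation: Ar = 3,4-bis(benzyloxy)-5-methoxyphenyl.

Assumption: the (S)-configured phosphinooxazoline ligand is taken to give the (2R,3R) product, by analogy with the sense known for (E)-1,2-diarylpropenes. If a trial shows the opposite sense, the (R)-ligand is used and nothing else changes.

**Route**

Step 1
Reactants: 1 5-bromo-2-hydroxy-3-methoxybenzaldehyde
Product: 3 5-bromo-3-methoxybenzene-1,2-diol, via aryl formate 2 (not isolated)
Conditions: H2O2 (30% aq), NaOH (aq), THF–H2O, 0 °C to rt, N2; then HCl (aq)
Reagents that add atoms: hydrogen peroxide, OO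
Why: Dakin oxidation: hydroperoxide adds to the aldehyde ortho to the phenoxide, the electron-rich aryl group migrates to oxygen and the formate 2 is hydrolysed in the same flask, which gives the 1,2-dihydroxy-3-methoxy pattern with the bromide para to the central oxygen.

Step 2
Reactants: 3 5-bromo-3-methoxybenzene-1,2-diol
Product: 4 1,2-bis(benzyloxy)-5-bromo-3-methoxybenzene (ArBr)
Conditions: BnBr (2.4 equiv), K2CO3, DMF, 60 °C, N2
Reagents that add atoms: benzyl bromide, BrCc1ccccc1
Why: Williamson etherification of both phenols gives benzyl ethers that should survive the palladium, copper and iridium steps and leave at the end by neutral hydrogenolysis.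

Step 3
Reactants: 4 ArBr; 5 propyne
Product: 6 1,2-bis(benzyloxy)-3-methoxy-5-(prop-1-yn-1-yl)benzene (Ar–C≡C–CH3)
Conditions: propyne (3 equiv, solution in THF), PdCl2(PhCN)2 (3 mol%), [HP(t-Bu)3]BF4 (6 mol%), CuI (3 mol%), iPr2NH, dioxane, rt, closed vessel
Reagents that add atoms: none
Why: Sonogashira coupling, in which the bulky electron-rich phosphine should allow oxidative addition to the electron-rich aryl bromide at room temperature so that the volatile alkyne stays in solution; the propyne methyl group is the future C2 or C3 methyl group.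

Step 4
Reactants: 6 Ar–C≡C–CH3
Product: 7 (Z)-2-(1-Ar-prop-1-en-2-yl)-4,4,5,5-tetramethyl-1,3,2-dioxaborolane (Ar cis to CH3, trans to boron)
Conditions: B2pin2 (1.1 equiv), CuCl (5 mol%), NaOt-Bu (10 mol%), P(p-tol)3 (6 mol%), MeOH (2 equiv), THF, rt
Reagents that add atoms: bis(pinacolato)diboron, CC1(C)OB(OC1(C)C)B1OC(C)(C)C(C)(C)O1
Why: Copper-catalysed formal hydroboration (syn borylcupration, then protonation of the C–Cu bond by methanol with retention): copper should go to the benzylic carbon, which the aryl group stabilises, and boron to the methyl-bearing carbon, so that H and boron end up cis and the aryl group trans to boron, which fixes the alkene geometry needed later.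

Step 5
Reactants: 7 alkenylboronate (2 equiv)
Product: 8 (1E,3E)-1,4-di-Ar-2,3-dimethylbuta-1,3-diene
Conditions: PdCl2(PPh3)2 (5 mol%), chloroacetone (1.5 equiv), K2CO3 (aq), MeOH–THF, 40 °C
Reagents that add atoms: none
Why: Palladium-catalysed oxidative homocoupling of an alkenylboronate: two transmetalations to divalent palladium and reductive elimination join the two boron-bearing carbons with retention at both alkenes, and chloroacetone returns zerovalent palladium to the divalent state; the new bond is the C2–C3 bond of the chain, formed between sp2 carbons so that no stereocentre is at stake.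

Step 6
Reactants: 8 (1E,3E)-1,4-di-Ar-2,3-dimethylbuta-1,3-diene
Product: 10 (2R,3R)-1,4-di-Ar-2,3-dimethylbutane, via monoene 9 (not isolated)
Conditions: H2 (50 bar), [Ir(cod)(L)][B(C6H3(CF3)2)4] (2 mol%; L = (S)-4-tert-butyl-2-[2-(di-o-tolylphosphino)phenyl]-4,5-dihydrooxazole, cod = cycloocta-1,5-diene), CH2Cl2, rt; then recrystallisation
Reagents that add atoms: none
Why: The cationic iridium complex loses cyclooctadiene under H2 to give an iridium dihydride that binds one ArCH=C(CH3)– unit of 8, inserts it into Ir–H and reductively eliminates, so that H2 is added syn to one face by 1,2-addition; the monoene 9 then re-enters the same cycle. The closest known reaction type is the iridium phosphinooxazoline hydrogenation of unfunctionalised (E)-trisubstituted aryl alkenes such as (E)-1,2-diarylpropenes, and the twofold hydrogenation of 2,3-disubstituted buta-1,3-dienes with the same catalyst family. No ring is closed. Both stereocentres are set by the catalyst alone: with the vinylic hydrogen of each alkene in the hindered quadrant next to the tert-butyl group, hydrogen should reach C2 and C3 from the face that is Si in 8 (C3 > C1 > CH3 at C2), which is the (R) sense at each carbon. The step needs the same facial choice twice, and the C2 symmetry of 8 secures this because both alkenes are the same E-configured substrate type (geometry fixed in steps 4 and 5); an error in either event should give mainly the meso isomer, which crystallisation of 10 is meant to remove, and not the enantiomer. Homogeneous iridium should leave the benzyl ethers, the methyl ethers and the arenes untouched.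

Step 7
Reactants: 10 (2R,3R)-1,4-di-Ar-2,3-dimethylbutane
Product: 11 Sauriol A
Conditions: H2 (1 atm), 10% Pd/C, EtOAc–MeOH, rt; filtration and concentration under argon
Reagents that add atoms: none
Why: Heterogeneous hydrogenolysis of the four benzyl aryl ethers under neutral conditions; the methyl ethers are inert and the stereocentres, which are not benzylic, cannot be touched.

**Compound list**

1 | 5-bromo-2-hydroxy-3-methoxybenzaldehyde | COc1cc(Br)cc(C=O)c1O | starting material
2 | 5-bromo-2-hydroxy-3-methoxyphenyl formate | COc1cc(Br)cc(OC=O)c1O | intermediate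
3 | 5-bromo-3-methoxybenzene-1,2-diol | COc1cc(Br)cc(O)c1O | intermediate
4 | 1,2-bis(benzyloxy)-5-bromo-3-methoxybenzene | COc1cc(Br)cc(OCc2ccccc2)c1OCc1ccccc1 | intermediate
5 | propyne | CC#C | starting material
6 | 1,2-bis(benzyloxy)-3-methoxy-5-(prop-1-yn-1-yl)benzene | CC#Cc1cc(OC)c(OCc2ccccc2)c(OCc2ccccc2)c1 | intermediate
7 | (Z)-2-{1-[3,4-bis(benzyloxy)-5-methoxyphenyl]prop-1-en-2-yl}-4,4,5,5-tetramethyl-1,3,2-dioxaborolane | C/C(B1OC(C)(C)C(C)(C)O1)=C\c1cc(OC)c(OCc2ccccc2)c(OCc2ccccc2)c1 | intermediate
8 | (1E,3E)-1,4-bis[3,4-bis(benzyloxy)-5-methoxyphenyl]-2,3-dimethylbuta-1,3-diene | C/C(=C\c1cc(OC)c(OCc2ccccc2)c(OCc2ccccc2)c1)C(/C)=C/c1cc(OC)c(OCc2ccccc2)c(OCc2ccccc2)c1 | intermediate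
9 | (1E,3R)-1,4-bis[3,4-bis(benzyloxy)-5-methoxyphenyl]-2,3-dimethylbut-1-ene | C/C(=C\c1cc(OC)c(OCc2ccccc2)c(OCc2ccccc2)c1)[C@H](C)Cc1cc(OC)c(OCc2ccccc2)c(OCc2ccccc2)c1 | intermediate
10 | (2R,3R)-1,4-bis[3,4-bis(benzyloxy)-5-methoxyphenyl]-2,3-dimethylbutane | COc1cc(C[C@@H](C)[C@H](C)Cc2cc(OCc3ccccc3)c(OCc3ccccc3)c(OC)c2)cc(OCc2ccccc2)c1OCc1ccccc1 | intermediate
11 | Sauriol A, 5,5'-[(2R,3R)-2,3-dimethylbutane-1,4-diyl]bis(3-methoxybenzene-1,2-diol) | COc1cc(C[C@@H](C)[C@H](C)Cc2cc(O)c(O)c(OC)c2)cc(O)c1O | target

**Summary**

Total step count: 7. Longest linear sequence: 7 steps (1 to 11).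

Steps most likely to fail:

Step 6. The risk is poor facial selectivity in one of the two hydrogenation events, so that the meso isomer forms in quantity. The reaction may also stall at the monoene, or hydrogen may add 1,4 and leave a tetrasubstituted alkene. The fallback uses known chemistry, sets out from bromide 4 and returns at 10. (4R)-4-Benzyl-3-propanoyl-1,3-oxazolidin-2-one F1 would be converted into its lithium enolate (LDA, THF, −78 °C) and coupled oxidatively with TiCl4. This should give the bis-imide (2S,3S)-1,4-bis[(4R)-4-benzyl-2-oxo-1,3-oxazolidin-3-yl]-2,3-dimethylbutane-1,4-dione F2, with both new centres set by bond formation anti to the benzyl groups of the auxiliaries. LiBH4 (THF, MeOH) would give (2S,3S)-2,3-dimethylbutane-1,4-diol F3 and return the auxiliary. TsCl in pyridine would give (2S,3S)-2,3-dimethylbutane-1,4-diyl bis(4-methylbenzenesulfonate) F4. The Grignard reagent [3,4-bis(benzyloxy)-5-methoxyphenyl]magnesium bromide F5, made from 4 with Mg in THF, would then be coupled twice with F4 under Li2CuCl4 catalysis (THF, −20 °C to rt) to give 10. The descriptor changes from (2S,3S) to (2R,3R) only because CH2Ar ranks below the neighbouring stereocentre whereas CH2O ranks above it.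

Step 5. The risk is protodeboronation or slow transmetalation of the α-branched alkenylboronate, or loss of alkene geometry during the coupling. The fallback sets out from 7 and returns at 8. One half of 7 would be converted by iododeboronation with retention (NaOH aq, I2, THF, 0 °C) into 1,2-bis(benzyloxy)-5-[(1E)-2-iodoprop-1-en-1-yl]-3-methoxybenzene F6. F6 would then be joined to the other half of 7 by a Suzuki–Miyaura cross-coupling (Pd(PPh3)4, K3PO4 aq, THF, 60 °C) to give 8.

Step 4. The risk is erosion of regioselectivity in the borylcupration by the electron-rich arene, so that boron ends up in part on the benzylic carbon, or reduction of the alkyne beyond the alkene stage. The fallback sets out from 4, bypasses steps 3 to 5 and returns at 8. It is a twofold Mizoroki–Heck arylation of 2,3-dimethylbuta-1,3-diene F7 with 4 (Pd(OAc)2, P(o-tol)3, Et3N, DMF, 100 °C). It would pass through 1,2-bis(benzyloxy)-5-[(1E)-2,3-dimethylbuta-1,3-dien-1-yl]-3-methoxybenzene F8. Syn β-hydride elimination should place each aryl group trans to the larger alkenyl substituent.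

**Further compounds**

F1 | step 6 | (4R)-4-benzyl-3-propanoyl-1,3-oxazolidin-2-one | CCC(=O)N1[C@H](Cc2ccccc2)COC1=O
F2 | step 6 | (2S,3S)-1,4-bis[(4R)-4-benzyl-2-oxo-1,3-oxazolidin-3-yl]-2,3-dimethylbutane-1,4-dione | O=C1OC[C@@H](Cc2ccccc2)N1C(=O)[C@@H](C)[C@H](C)C(=O)N1[C@H](Cc2ccccc2)COC1=O
F3 | step 6 | (2S,3S)-2,3-dimethylbutane-1,4-diol | OC[C@@H](C)[C@H](C)CO
F4 | step 6 | (2S,3S)-2,3-dimethylbutane-1,4-diyl bis(4-methylbenzenesulfonate) | Cc1ccc(cc1)S(=O)(=O)OC[C@@H](C)[C@H](C)COS(=O)(=O)c1ccc(C)cc1
F5 | step 6 | [3,4-bis(benzyloxy)-5-methoxyphenyl]magnesium bromide | COc1cc([Mg]Br)cc(OCc2ccccc2)c1OCc1ccccc1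
F6 | step 5 | 1,2-bis(benzyloxy)-5-[(1E)-2-iodoprop-1-en-1-yl]-3-methoxybenzene | C/C(I)=C\c1cc(OC)c(OCc2ccccc2)c(OCc2ccccc2)c1
F7 | step 4 | 2,3-dimethylbuta-1,3-diene | CC(=C)C(C)=C
F8 | step 4 | 1,2-bis(benzyloxy)-5-[(1E)-2,3-dimethylbuta-1,3-dien-1-yl]-3-methoxybenzene | C=C(C)/C(C)=C/c1cc(OC)c(OCc2ccccc2)c(OCc2ccccc2)c1
A1 | direct plan | 3,4-diisopropoxy-5-methoxybenzaldehyde | O=Cc1cc(OC)c(OC(C)C)c(OC(C)C)c1
A2 | direct plan | (4R)-4-[(3,4-diisopropoxy-5-methoxyphenyl)methyl]oxolan-2-one | O=C1C[C@@H](Cc2cc(OC)c(OC(C)C)c(OC(C)C)c2)CO1
A3 | direct plan | (3S,4R)-3-[(3,4-diisopropoxy-5-methoxyphenyl)(hydroxy)methyl]-4-[(3,4-diisopropoxy-5-methoxyphenyl)methyl]oxolan-2-one (carbinol epimers) | O=C1[C@H](C(O)c2cc(OC)c(OC(C)C)c(OC(C)C)c2)[C@@H](Cc3cc(OC)c(OC(C)C)c(OC(C)C)c3)CO1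
A4 | direct plan | (2R,3R)-2,3-bis[(3,4-diisopropoxy-5-methoxyphenyl)methyl]butane-1,4-diyl dimethanesulfonate | CS(=O)(=O)OC[C@H](Cc1cc(OC)c(OC(C)C)c(OC(C)C)c1)[C@@H](Cc2cc(OC)c(OC(C)C)c(OC(C)C)c2)COS(C)(=O)=O
A5 | direct plan | (2R,3R)-1,4-bis(3,4-diisopropoxy-5-methoxyphenyl)-2,3-dimethylbutane | C[C@H](Cc1cc(OC)c(OC(C)C)c(OC(C)C)c1)[C@@H](Cc2cc(OC)c(OC(C)C)c(OC(C)C)c2)C
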